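All runs were generated by integration with constants of no real substance; noise was put on by code.

If target at a fixed time falls with the charge c as Y/(1 + c/C), where Y is the target of a very thin flask, then dividing two flasks read at the same minute removes time and leaves C, which you can call the penalty charge.

| setting | dawn | midnight | alpha | beta | epsilon | delta | eta |
|---|---|---|---|---|---|---|---|
| substrate | 0.014 M | 0.049 M | 0.080 M | 0.12 M | 0.015 M | 0.15 M | 0.057 M |
| gas | 2.4 mM (held) | 2.4 mM (held) | 2.4 mM (held) | 2.4 mM (held) | 2.4 mM (held) | 2.4 mM (held) | 2.4 mM (held) |
| remark | run made earlier | run made earlier |  |  |  |  |  |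
| time |  |  | 1.5 h | 1.5 h | 1.5 h | 1.5 h | 1.5 h |

- dawn (time / min: target / %): 6.00: 1.4; 15.0: 3.9; 30.0: 11.7; 50.0: 24.7; 60.0: 29.7
- midnight (time / min: target / %): 12.0: 1.8; 25.0: 10.0; 40.0: 15.5; 50.0: 21.2; 60.0: 26.3

(scatter of a reading: 1 percentage point)

* ranking by amount of target, in percent of the substrate charged, from high to low, at 1.5 h (alpha / beta / epsilon / delta / eta)
* the amount of target, in percent of the substrate charged of the flask you put first, at 1.5 h
* the amount of target, in percent of the substrate charged of the flask you put last, at 1.5 h

- a species is counted by the substrate in it: one side product counts as two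
- at the start none of reagent is dissolved
- the numbers in the tables scatter with a standard deviation of 1 percentage point
- what may be going on: substrate -> intermediate; reagent + intermediate -> target; gas <-> reagent; 2 reagent -> homo dimer; substrate + intermediate -> side product

Start with time. Dawn gained 18 percentage points between 30.0 min and 60.0 min, and the same span again reaches 1.5 h. I take the rise as straight, which gives 47.7 %, and epsilon, charged nearly like dawn, should stand about there. Now the ratio: at 60.0 min, dawn over midnight is R = 1.13. With d and m the dawn and midnight charges, R = (C + m)/(C + d), so C = (m − Rd)/(R − 1) = 0.257 M. Carrying dawn's 47.7 % to delta's charge gives 31.8 %, and yield falls as charge rises, so you rank the flasks epsilon, eta, alpha, beta, delta.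

The weak link is R, which rests on a gap of 3.4 points between readings that each scatter by 1 point. Both runs were also read at 50.0 min, so sum the two shared times on each side. Then R = 1.15, and 0.227 M stands as the penalty charge, the scale of charge in that falling yield. Delta becomes 30.5 %.

The forecast ranks epsilon > eta > alpha > beta > delta, with 42 % first (range 37 % to 47 %) and 24 % last (range 13 % to 32 %), on the ground that “the second-order side reaction, substrate + intermediate, competes more as charge rises”. Its order is mine, but my top of 47.7 % stands higher, and so does my low of 30.5 %.

The simulation gives epsilon > eta > alpha > beta > delta, with 46.2 % first and 33.0 % last, so the forecast's order and top hold and its low lies 9 points under.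

    substrate → intermediate (k = 0.0102 min⁻¹)
    reagent + intermediate → target (k = 17.6 M⁻¹ min⁻¹)
    gas ⇌ reagent, rate k3*(csat - [reagent]) (kL = 0.488 min⁻¹)
    2 reagent → homo dimer (k = 4.45 M⁻¹ min⁻¹)
    substrate + intermediate → side product (k = 0.0250 M⁻¹ min⁻¹)

In delta at 1.50 h, substrate still held 37.6 % and its step to intermediate was running, with intermediate at 22.3 % while reagent, at 0.00108 M, stood below its saturation of 2.4 mM. Beside the capture to target, substrate with intermediate had made 7.08 % of side product. Scaled from epsilon's 46.2 % with C = 0.227 M, delta comes to 29.7 % against its 33.0 %, and the neighbour of delta charged with 0.60 M comes to 13.5 %; that flask holds 13.7 % of target.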